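An equilibrium constant of 30 starts the quarrel over this flask.

D 0.12 M; Z 0.120 M; X 18 mM; E 0.12 M

    L + X + D → X + Q (k1 = 217 /M²/h)
    L + X + E → X + G (k2 = 18.7 /M²/h)
    Z ⇌ L, rate k3*(cs3 - [L]) while solid is left; crystals form when [L] > cs3 (cs3 = 0.097 M, k3 = 0.413 /h)
    X ⇌ J (K4 = 30, k4 = 0.0830 /h)

- the form that holds most of the catalyst when 30 % of the D and E together are converted (X / J)
- its share of the catalyst then

- X is single-handed; D and E are mirror images of each other, charged as a racemate, each of them at the stated concentration
- as a solid, counted per litre of solution: Z
- at the start none of Z is in solution
- charge of D (flask): 0.12 M

The first party reads equilibrium: J would hold 96.8 % of the catalyst and X 3.23 %, so the answer is J. This is thermodynamic against kinetic control of the catalyst's form. The second party reads the clock: the flask is charged with X and no J, and the excess of X over its equilibrium share decays exponentially at λ, the forward constant 0.0830 /h plus the back constant 0.00277 /h, together 0.0858 /h.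

Equal shares are the zero of this scale. The decay reaches them at 8.48 h, and that crossover time t×, the moment X and J stand level, sorts the answer: a conversion arriving earlier finds mostly X, a later one mostly J.

So when does it arrive? My own reckoning: the conversion asked for is 0.0720 M of D and E together, and the charge of Z covers it. With X, D and E at their charges, L is spent with a combined coefficient 0.509 /h. Balanced against dissolution, this holds L near 0.0434 M and gives 0.0221 M/h. That rate needs 3.26 h, which I take as a floor, since L starts from zero, with none of Z in solution, and X and D fall from their charges. To arrive before t×, the mean rate must be at least 0.00849 M/h, which is less than that balanced estimate at full charges, and I judge the gap wide enough to absorb the slow start and the falling X and D. I commit to X, with a share above equal and below 76.4 %.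

The forecast sides with the clock: X at 63 %, range 57 % to 69 %, holding that “about a third has become J by then”. Its range is narrower than mine.

The simulation gives X at 59.9 %, inside the forecast's range, with the conversion reached at 6.24 h, which is 2.24 h ahead of t×. The equilibrium reading has its region past t×: at 15.0 h this flask has J at 70.0 %. In the flask with twice the X, the same conversion comes at 4.13 h, further ahead of the same t×, and the clock puts X there at 71.1 %.

(The constants are assumed; what happens was integrated by code.)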